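A small charge of starting complex meets a surplus of incoming ligand (0.30 mM on Monday's), while a large one does not (1.5 mM on Thursday's).

    starting complex + incoming ligand ⇌ leaving ligand + complex with one exchanged (K1 = 59, k1 = 320 /M/s)
    complex with one exchanged + incoming ligand ⇌ leaving ligand + complex with two exchanged (K2 = 0.44, k2 = 340 /M/s)
    starting complex + complex with two exchanged ⇌ idle adduct, settled at all times (K3 = 2600 /M)

| flask | starting complex | incoming ligand | time | remark |
|---|---|---|---|---|
| Monday's | 0.30 mM (in portions, 2) | 1.05 mM | 80 s | the portions of starting complex follow each other after 10 s, the first at the start |
| Friday's | 0.40 mM (in portions, 2) | 1.05 mM | 80 s | the portions of starting complex follow each other after 10 s, the first at the start |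
| Sunday's | 0.60 mM (in portions, 2) | 1.05 mM | 80 s | the portions of starting complex follow each other after 10 s, the first at the start |
| Wednesday's | 1.0 mM (in portions, 2) | 1.05 mM | 80 s | the portions of starting complex follow each other after 10 s, the first at the start |
| Thursday's | 1.5 mM (in portions, 2) | 1.05 mM | 80 s | the portions of starting complex follow each other after 10 s, the first at the start |

- in percentages every species weighs as the starting complex in it: one idle adduct counts as two
- for complex with two exchanged the idle adduct is counted in
- in an amount of complex with two exchanged, one idle adduct counts as one complex with two exchanged
- the concentration of complex with two exchanged that is asked is that of its free form alone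
- "hardly changes" means that all values lie within two and a half points (for a concentration: within two and a half percent of the largest)
- run time (Monday's): 80 s

* [complex with two exchanged] (only what is free in solution) at the end for Monday's, Friday's, Sunday's, Wednesday's, Thursday's, in this order
* the course of these numbers from the first flask to the last (rises, then falls / rises all the way / falls all the way / hardly changes / falls, then rises)

- Take the second step at balance. Its forward rate is k·c(complex with one exchanged)·c(incoming ligand), and its backward rate has the same k divided by 0.44.
- Divide one by the other and time drops out: c(complex with two exchanged)/c(complex with one exchanged) = 0.44·c(incoming ligand)/c(leaving ligand). Call the right side the split quotient.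
- You may use balance at the end. The forward half-life of complex with one exchanged on Monday's is 1.9 s, by that step alone, far shorter than the 70.0 s after the second portion.
- First extreme, Monday's: the first constant, 59, is far above the second, so let the first step finish. Then c(incoming ligand) is 0.750 mM, c(leaving ligand) is 0.30 mM, and the split quotient is 1.10.
- That is Monday's ceiling, since each second exchange takes one incoming ligand and frees one leaving ligand. Carrying this through the balance, I get 0.119 mM on Monday's and 0.123 mM on Friday's.
- Second extreme, Thursday's: incoming ligand is the limiting reagent, with 1.05 mM against 1.5 mM of starting complex. Let the first step use up its charge, and its balance leaves 0.0415 mM of incoming ligand. The split quotient drops to 0.0174, which gives 0.0183 mM.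
- These figures are estimates, not bounds. Mine rise from 0.119 mM on Monday's to 0.123 mM on Friday's and fall to 0.0183 mM on Thursday's, so I expect the row to rise and then fall.
- The forecast gives 0.118 mM, 0.122 mM, 0.107 mM, 0.045 mM, 0.0137 mM, course rises, then falls, having “treated each flask as essentially at equilibrium”. Its Thursday's value is lower than my 0.0183 mM.
- The flasks give 0.119 mM, 0.122 mM, 0.107 mM, 0.0455 mM, 0.0138 mM, course rises, then falls.
- Monday's ends with complex with one exchanged at 59.3% of the charge, so its reading of the ratio is 0.669, below the ceiling 1.10.
- On Sunday's, incoming ligand ends at 34% of its charge and leaving ligand at 0.691 mM, so the split quotient is 0.228.
- Multiply by Sunday's complex with one exchanged, 78.2% of the charge, and you get 0.107 mM, where Sunday's flask reads 0.107 mM.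

The constants are invented; the result is computed.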